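**Retrosynthetic overview**

1. Last C–C bond (C2′–C3′ of the side chain): lithiation–borylation of a tricyclic primary alkylboronate with an α-lithiated (R)-allylic carbamate, then oxidation. The carbinol carbon is used as a carbanion instead of as a ketone electrophile, and this sets the tertiary allylic alcohol directly.
2. Tricycle: intramolecular Diels–Alder of a 2-silyloxycyclohexa-1,3-diene onto a tethered (E)-2-methylbut-2-enoyl ketone. It closes the bicyclo[2.2.2]octane and ring B together and sets four stereocentres.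
3. Ring A (cyclohexenone) with its quaternary carbon: catalytic asymmetric Diels–Alder of an aminosilyloxydiene with a 2-substituted acrolein. The formyl group becomes the vinyl, then boronate, handle.
4. Acrolein: α-methylenation of a 1,5-keto aldehyde made by an organocatalytic Mukaiyama–Michael addition, which sets the secondary methyl centre.
5. Ring order: ring A first (step 4), then the bridging ring and ring B in one operation (step 6).

Locants of tricyclic compounds are those of tricyclo[5.3.1.0^3,8]undecane as used in the names: C4 carries the oxygen, C7 the side chain, C10 the bridging carbonyl. In all of them the C2 and C3 methyls are syn to the C9–C10 bridge, the C6 methyl is axial on ring B and cis to the C7 side chain, and the C4 oxygen is equatorial (trans to the C3 methyl).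

Assumption: the facial sense of the two organocatalysts (steps 2 and 4) is taken from the published models; if a trial shows the opposite sense, the mirror-image catalyst is used.

**Route**

Step 1
Reactants: 1 (E)-3-methylpent-3-en-2-one
Product: 2 trimethyl{[(3E)-3-methylpenta-1,3-dien-2-yl]oxy}silane
Conditions: LiN(iPr)2, THF, −78 °C; Me3SiCl
Reagents that add atoms: chlorotrimethylsilane, C[Si](C)(C)Cl
Why: Kinetic deprotonation at the methyl group (α′) of the enone and O-silylation (silyl enol ether formation) give the cross-conjugated 2-silyloxydiene; no stereocentre is formed.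

Step 2
Reactants: 2 trimethyl{[(3E)-3-methylpenta-1,3-dien-2-yl]oxy}silane and 3 (E)-but-2-enal
Product: 4 (3S,6E)-3,6-dimethyl-5-oxooct-6-enal
Conditions: (2R,5R)-5-benzyl-2-tert-butyl-3-methylimidazolidin-4-one·2,4-dinitrobenzoic acid (20 mol%), tBuOH/iPrOH, −20 °C
Reagents that add atoms: none
Why: Organocatalytic Mukaiyama–Michael addition: the chiral iminium ion of the enal is attacked at its β-carbon by the CH2 terminus of the silyl enol ether on the face left open by the catalyst, which sets the methyl-bearing centre (3S here, C6 of the tricycle).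

Step 3
Reactants: 4 (3S,6E)-3,6-dimethyl-5-oxooct-6-enal
Product: 5 (3R,6E)-3,6-dimethyl-2-methylidene-5-oxooct-6-enal
Conditions: aq. CH2O, pyrrolidine (10 mol%), EtCO2H (10 mol%), iPrOH, 45 °C
Reagents that add atoms: formaldehyde, C=O
Why: Organocatalytic α-methylenation (enamine Mannich addition then elimination) is selective for the aldehyde over the ketone and leaves the β-stereocentre untouched (the descriptor changes only through priorities).

Step 4
Reactants: 5 (3R,6E)-3,6-dimethyl-2-methylidene-5-oxooct-6-enal and 6 (1E)-3-[(tert-butyldimethylsilyl)oxy]-N,N-dimethylbuta-1,3-dien-1-amine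
Product: 8 (1R)-1-[(2R,5E)-5-methyl-4-oxohept-5-en-2-yl]-4-oxocyclohex-2-ene-1-carbaldehyde, via aminosilyloxy cycloadduct 7 (not isolated)
Conditions: (R,R)-tetra(1-naphthyl)-TADDOL (20 mol%), PhMe, −80 °C; then aq. HF, MeCN, 0 °C
Reagents that add atoms: none
Why: Hydrogen-bond-catalysed Diels–Alder reaction: the diol activates the formyl group, the CH2 terminus of the diene bonds to the acrolein CH2 and the amino-bearing carbon to the α-carbon, so the quaternary carbon is created under catalyst control; HF then eliminates dimethylamine and cleaves the silyl enol ether to give the 4,4-disubstituted cyclohexenone.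

Step 5
Reactants: 8 (1R)-1-[(2R,5E)-5-methyl-4-oxohept-5-en-2-yl]-4-oxocyclohex-2-ene-1-carbaldehyde
Product: 9 (4R)-4-ethenyl-4-[(2R,5E)-5-methyl-4-oxohept-5-en-2-yl]cyclohex-2-en-1-one
Conditions: CH2I2, Zn, Ti(OiPr)4, THF, 23 °C
Reagents that add atoms: diiodomethane, ICI
Why: Takai–Lombardo methylenation converts the aldehyde selectively in the presence of the two ketones; no stereocentre is touched.

Step 6
Reactants: 9 (4R)-4-ethenyl-4-[(2R,5E)-5-methyl-4-oxohept-5-en-2-yl]cyclohex-2-en-1-one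
Product: 12 (1R,2R,3S,6R,7R,8S)-10-[(tert-butyldimethylsilyl)oxy]-7-ethenyl-2,3,6-trimethyltricyclo[5.3.1.0^3,8]undec-9-en-4-one, via lithium dienolate 10 (not isolated), via silyloxydiene 11 (not isolated)
Conditions: LiN(iPr)2, THF, −78 °C; tBuMe2SiOTf, −78 °C; then PhMe, 110 °C
Reagents that add atoms: tert-butyldimethylsilyl trifluoromethanesulfonate, CC(C)(C)[Si](C)(C)OS(=O)(=O)C(F)(F)F
Why: Kinetic α′-enolisation of the less hindered ring enone and O-silylation give the 2-silyloxydiene, which undergoes an intramolecular Diels–Alder reaction; the tether on the quaternary carbon fixes the diene face and points the acyl carbon toward the C7–C11 bridge, and suprafacial addition of the E-alkene places both new methyls syn, so C1, C2, C3 and C8 are set together.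

Step 7
Reactants: 12 (1R,2R,3S,6R,7R,8S)-10-[(tert-butyldimethylsilyl)oxy]-7-ethenyl-2,3,6-trimethyltricyclo[5.3.1.0^3,8]undec-9-en-4-one
Product: 13 (1R,2R,3S,4R,6R,7R,8S)-10-[(tert-butyldimethylsilyl)oxy]-7-ethenyl-2,3,6-trimethyltricyclo[5.3.1.0^3,8]undec-9-en-4-ol
Conditions: Li, NH3(l), THF, MeOH, −78 °C
Reagents that add atoms: none
Why: Dissolving-metal reduction of the ketone is under thermodynamic control and gives the equatorial C4 alcohol (the axial epimer would be syn-axial to the C6 methyl); the isolated vinyl group and the silyl enol ether are not reduced.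

Step 8
Reactants: 13 (1R,2R,3S,4R,6R,7R,8S)-10-[(tert-butyldimethylsilyl)oxy]-7-ethenyl-2,3,6-trimethyltricyclo[5.3.1.0^3,8]undec-9-en-4-ol
Product: 15 (1R,2R,3S,4R,6R,7S,8S)-10-[(tert-butyldimethylsilyl)oxy]-2,3,6-trimethyl-7-[2-(4,4,5,5-tetramethyl-1,3,2-dioxaborolan-2-yl)ethyl]tricyclo[5.3.1.0^3,8]undec-9-en-4-ol, via O-boryl boronate 14 (not isolated)
Conditions: pinacolborane (2.5 equiv), [Ir(cod)Cl]2 (2 mol%), dppe (4 mol%), CH2Cl2, 23 °C; aqueous work-up
Reagents that add atoms: pinacolborane, CC1(C)OBOC1(C)C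
Why: Iridium-catalysed anti-Markovnikov hydroboration of the terminal alkene gives the primary boronate; the hydroxyl is borylated in passing and freed again on work-up, and no stereocentre is formed.

Step 9
Reactants: 16 (2R)-but-3-en-2-ol
Product: 17 (2R)-but-3-en-2-yl N,N-di(propan-2-yl)carbamate
Conditions: iPr2NCOCl, Et3N, CH2Cl2, reflux
Reagents that add atoms: N,N-di(propan-2-yl)carbamoyl chloride, CC(C)N(C(C)C)C(=O)Cl
Why: O-Carbamoylation of the alcohol installs the directing and leaving group without touching the stereocentre.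

Step 10
Reactants: 15 (1R,2R,3S,4R,6R,7S,8S)-10-[(tert-butyldimethylsilyl)oxy]-2,3,6-trimethyl-7-[2-(4,4,5,5-tetramethyl-1,3,2-dioxaborolan-2-yl)ethyl]tricyclo[5.3.1.0^3,8]undec-9-en-4-ol and 17 (2R)-but-3-en-2-yl N,N-di(propan-2-yl)carbamate
Product: 21 (1R,2R,3S,4R,6R,7S,8S)-10-[(tert-butyldimethylsilyl)oxy]-7-[(3S)-3-hydroxy-3-methylpent-4-en-1-yl]-2,3,6-trimethyltricyclo[5.3.1.0^3,8]undec-9-en-4-ol, via lithiated carbamate 18 (not isolated), via boronate complex 19 (not isolated), via tertiary boronic ester 20 (not isolated)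
Conditions: 17 (2.6 equiv), sBuLi (2.5 equiv), TMEDA, Et2O, −78 °C; then 15; −78 → 35 °C; then NaOH, H2O2, THF, 0 °C
Reagents that add atoms: hydrogen peroxide, OO
Why: Hoppe–Aggarwal lithiation–borylation: deprotonation of 17 with retention gives the configurationally stable α-oxy carbanion 18 (a reversed-polarity equivalent of a ketone carbon), which adds to boron with retention; antiperiplanar 1,2-migration of the primary alkyl group with inversion expels the carbamate, and oxidation with retention gives the 3S tertiary allylic alcohol, while one extra equivalent of 18 is consumed by the C4 hydroxyl and the masked C10 ketone cannot be attacked or allylborated.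

Step 11
Reactants: 21 (1R,2R,3S,4R,6R,7S,8S)-10-[(tert-butyldimethylsilyl)oxy]-7-[(3S)-3-hydroxy-3-methylpent-4-en-1-yl]-2,3,6-trimethyltricyclo[5.3.1.0^3,8]undec-9-en-4-ol
Product: 22 (1R,2R,3S,4R,6R,7S,8S)-10-[(tert-butyldimethylsilyl)oxy]-7-[(3S)-3-hydroxy-3-methylpent-4-en-1-yl]-2,3,6-trimethyltricyclo[5.3.1.0^3,8]undec-9-en-4-yl acetate
Conditions: Ac2O (1.5 equiv), DMAP, pyridine, CH2Cl2, 0 → 23 °C
Reagents that add atoms: acetic anhydride, CC(=O)OC(C)=O
Why: Nucleophile-catalysed acylation takes the secondary alcohol much faster than the tertiary allylic one; no stereocentre changes.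

Step 12
Reactants: 22 (1R,2R,3S,4R,6R,7S,8S)-10-[(tert-butyldimethylsilyl)oxy]-7-[(3S)-3-hydroxy-3-methylpent-4-en-1-yl]-2,3,6-trimethyltricyclo[5.3.1.0^3,8]undec-9-en-4-yl acetate
Product: 23 (1R,2R,3S,4R,6R,7S,8S)-7-[(3S)-3-hydroxy-3-methylpent-4-en-1-yl]-2,3,6-trimethyl-10-oxotricyclo[5.3.1.0^3,8]undecan-4-yl acetate
Conditions: Bu4NF, AcOH, THF, 0 °C
Reagents that add atoms: none
Why: Buffered fluoride desilylation of the silyl enol ether releases the bridging ketone (protonation at the C9 methylene creates no stereocentre; the bridgehead C1 cannot epimerise), and the acetate and tertiary allylic alcohol survive.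

**Compound list**

1 | (E)-3-methylpent-3-en-2-one | CC(=O)/C(C)=C/C | starting material
2 | trimethyl{[(3E)-3-methylpenta-1,3-dien-2-yl]oxy}silane | C=C(O[Si](C)(C)C)/C(C)=C/C | intermediate
3 | (E)-but-2-enal | C/C=C/C=O | starting material
4 | (3S,6E)-3,6-dimethyl-5-oxooct-6-enal | O=CC[C@H](C)CC(=O)/C(C)=C/C | intermediate
5 | (3R,6E)-3,6-dimethyl-2-methylidene-5-oxooct-6-enal | C=C(C=O)[C@H](C)CC(=O)/C(C)=C/C | intermediate
6 | (1E)-3-[(tert-butyldimethylsilyl)oxy]-N,N-dimethylbuta-1,3-dien-1-amine | C=C(O[Si](C)(C)C(C)(C)C)/C=C/N(C)C | starting material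
7 | (1R)-4-[(tert-butyldimethylsilyl)oxy]-2-(dimethylamino)-1-[(2R,5E)-5-methyl-4-oxohept-5-en-2-yl]cyclohex-3-ene-1-carbaldehyde (C2 epimers converge) | O=C[C@]1(CCC(O[Si](C)(C)C(C)(C)C)=CC1N(C)C)[C@H](C)CC(=O)/C(C)=C/C | intermediate
8 | (1R)-1-[(2R,5E)-5-methyl-4-oxohept-5-en-2-yl]-4-oxocyclohex-2-ene-1-carbaldehyde | O=C[C@]1(CCC(=O)C=C1)[C@H](C)CC(=O)/C(C)=C/C | intermediate
9 | (4R)-4-ethenyl-4-[(2R,5E)-5-methyl-4-oxohept-5-en-2-yl]cyclohex-2-en-1-one | C=C[C@]1(CCC(=O)C=C1)[C@H](C)CC(=O)/C(C)=C/C | intermediate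
10 | lithium (4R)-4-ethenyl-4-[(2R,5E)-5-methyl-4-oxohept-5-en-2-yl]cyclohexa-1,5-dien-1-olate | C=C[C@]1(CC=C([O-])C=C1)[C@H](C)CC(=O)/C(C)=C/C.[Li+] | intermediate
11 | tert-butyl({(4R)-4-ethenyl-4-[(2R,5E)-5-methyl-4-oxohept-5-en-2-yl]cyclohexa-1,5-dien-1-yl}oxy)dimethylsilane | C=C[C@]1(CC=C(O[Si](C)(C)C(C)(C)C)C=C1)[C@H](C)CC(=O)/C(C)=C/C | intermediate
12 | (1R,2R,3S,6R,7R,8S)-10-[(tert-butyldimethylsilyl)oxy]-7-ethenyl-2,3,6-trimethyltricyclo[5.3.1.0^3,8]undec-9-en-4-one | C=C[C@@]12C[C@H]3C(O[Si](C)(C)C(C)(C)C)=C[C@@H]1[C@](C)([C@@H]3C)C(=O)C[C@H]2C | intermediate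
13 | (1R,2R,3S,4R,6R,7R,8S)-10-[(tert-butyldimethylsilyl)oxy]-7-ethenyl-2,3,6-trimethyltricyclo[5.3.1.0^3,8]undec-9-en-4-ol | C=C[C@@]12C[C@H]3C(O[Si](C)(C)C(C)(C)C)=C[C@@H]1[C@](C)([C@@H]3C)[C@H](O)C[C@H]2C | intermediate
14 | (1R,2R,3S,4R,6R,7S,8S)-10-[(tert-butyldimethylsilyl)oxy]-2,3,6-trimethyl-4-[(4,4,5,5-tetramethyl-1,3,2-dioxaborolan-2-yl)oxy]-7-[2-(4,4,5,5-tetramethyl-1,3,2-dioxaborolan-2-yl)ethyl]tricyclo[5.3.1.0^3,8]undec-9-ene | CC1(C)OB(CC[C@@]23C[C@H]4C(O[Si](C)(C)C(C)(C)C)=C[C@@H]2[C@](C)([C@@H]4C)[C@H](OB5OC(C)(C)C(C)(C)O5)C[C@H]3C)OC1(C)C | intermediate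
15 | (1R,2R,3S,4R,6R,7S,8S)-10-[(tert-butyldimethylsilyl)oxy]-2,3,6-trimethyl-7-[2-(4,4,5,5-tetramethyl-1,3,2-dioxaborolan-2-yl)ethyl]tricyclo[5.3.1.0^3,8]undec-9-en-4-ol | CC1(C)OB(CC[C@@]23C[C@H]4C(O[Si](C)(C)C(C)(C)C)=C[C@@H]2[C@](C)([C@@H]4C)[C@H](O)C[C@H]3C)OC1(C)C | intermediate
16 | (2R)-but-3-en-2-ol | C=C[C@@H](C)O | starting material
17 | (2R)-but-3-en-2-yl N,N-di(propan-2-yl)carbamate | C=C[C@@H](C)OC(=O)N(C(C)C)C(C)C | intermediate
18 | (2R)-2-lithiobut-3-en-2-yl N,N-di(propan-2-yl)carbamate | C=C[C@@]([Li])(C)OC(=O)N(C(C)C)C(C)C | intermediate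
19 | dilithium salt of the boronate complex of 15 (as C4 alkoxide) with 18 | C=C[C@@](C)(OC(=O)N(C(C)C)C(C)C)[B-]1(CC[C@@]23C[C@H]4C(O[Si](C)(C)C(C)(C)C)=C[C@@H]2[C@](C)([C@@H]4C)[C@H]([O-])C[C@H]3C)OC(C)(C)C(C)(C)O1.[Li+].[Li+] | intermediate
20 | lithium alkoxide of (1R,2R,3S,4R,6R,7S,8S)-10-[(tert-butyldimethylsilyl)oxy]-2,3,6-trimethyl-7-[(3R)-3-methyl-3-(4,4,5,5-tetramethyl-1,3,2-dioxaborolan-2-yl)pent-4-en-1-yl]tricyclo[5.3.1.0^3,8]undec-9-en-4-ol | C=C[C@@](C)(B1OC(C)(C)C(C)(C)O1)CC[C@@]23C[C@H]4C(O[Si](C)(C)C(C)(C)C)=C[C@@H]2[C@](C)([C@@H]4C)[C@H]([O-])C[C@H]3C.[Li+] | intermediate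
21 | (1R,2R,3S,4R,6R,7S,8S)-10-[(tert-butyldimethylsilyl)oxy]-7-[(3S)-3-hydroxy-3-methylpent-4-en-1-yl]-2,3,6-trimethyltricyclo[5.3.1.0^3,8]undec-9-en-4-ol | C=C[C@@](C)(O)CC[C@@]12C[C@H]3C(O[Si](C)(C)C(C)(C)C)=C[C@@H]1[C@](C)([C@@H]3C)[C@H](O)C[C@H]2C | intermediate
22 | (1R,2R,3S,4R,6R,7S,8S)-10-[(tert-butyldimethylsilyl)oxy]-7-[(3S)-3-hydroxy-3-methylpent-4-en-1-yl]-2,3,6-trimethyltricyclo[5.3.1.0^3,8]undec-9-en-4-yl acetate | C=C[C@@](C)(O)CC[C@@]12C[C@H]3C(O[Si](C)(C)C(C)(C)C)=C[C@@H]1[C@](C)([C@@H]3C)[C@H](OC(C)=O)C[C@H]2C | intermediate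
23 | (1R,2R,3S,4R,6R,7S,8S)-7-[(3S)-3-hydroxy-3-methylpent-4-en-1-yl]-2,3,6-trimethyl-10-oxotricyclo[5.3.1.0^3,8]undecan-4-yl acetate | C=C[C@@](C)(O)CC[C@@]12C[C@H]3C(=O)C[C@@H]1[C@](C)([C@@H]3C)[C@H](OC(C)=O)C[C@H]2C | target

**Step count and risks**

Total step count: 12. Longest linear sequence: 11 (steps 1–8 and 10–12; step 9 is a one-step branch).

The three steps most likely to fail are steps 4, 6 and 10.

For step 4, the α-substituent of the acrolein is branched and its stereocentre may oppose the catalyst. The fallback sets out from 5 and comes back at 8. Cycloaddition of 5 with 2-(triisopropylsilyloxy)buta-1,3-diene under a cationic chiral oxazaborolidine Lewis acid ((S)-o-tolyl-CBS activated by HNTf2, CH2Cl2, −78 °C) gives the silyl enol ether aldehyde (1S)-1-[(2R,5E)-5-methyl-4-oxohept-5-en-2-yl]-4-[(triisopropylsilyl)oxy]cyclohex-3-ene-1-carbaldehyde F1. Saegusa–Ito dehydrogenation of F1 (Pd(OAc)2, MeCN, 23 °C) places the double bond toward the quaternary carbon and gives 8.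

For step 6, the base may enolise the side-chain ketone instead of the ring enone, and the resulting silyl dienol ether is a dead end. The fallback sets out from 5 and 6 and comes back at 11, which is then heated to 12 as in step 6. The cycloaddition of step 4 is run without the HF treatment and the cycloadduct 7 is isolated. Wittig methylenation (Ph3P=CH2, THF, −78 °C) of its aldehyde gives (6R)-3-[(tert-butyldimethylsilyl)oxy]-6-ethenyl-N,N-dimethyl-6-[(2R,5E)-5-methyl-4-oxohept-5-en-2-yl]cyclohex-2-en-1-amine F2. N-Methylation (MeOTf, CH2Cl2, −78 °C) gives the allylic ammonium salt (6R)-3-[(tert-butyldimethylsilyl)oxy]-6-ethenyl-N,N,N-trimethyl-6-[(2R,5E)-5-methyl-4-oxohept-5-en-2-yl]cyclohex-2-en-1-aminium trifluoromethanesulfonate F3. With iPr2NEt (0 → 23 °C) F3 loses trimethylamine in a vinylogous (1,4) elimination through the silyloxyallyl cation and gives the ring silyloxydiene 11 regiospecifically, with no strong base ever in contact with the side-chain ketone. This elimination is untested on such substrates and rests on the analogy with soft enolisation of an O-silylated enone.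

For step 10, the boronate is hindered, the lithiated allylic carbamate could borylate at its γ-carbon, and the free alkoxide costs reagent. The fallback sets out from 13 and comes back at 21.
- Hydroboration of 13 with 9-BBN (THF, 23 °C) gives 9-{2-[(1R,2R,3S,4R,6R,7S,8S)-10-[(tert-butyldimethylsilyl)oxy]-4-hydroxy-2,3,6-trimethyltricyclo[5.3.1.0^3,8]undec-9-en-7-yl]ethyl}-9-borabicyclo[3.3.1]nonane F4.
- F4 is coupled in the same pot (Pd(dppf)Cl2, K3PO4, DMF/H2O, 50 °C) with (E)-3-iodobut-2-en-1-ol to the allylic alcohol (1R,2R,3S,4R,6R,7S,8S)-10-[(tert-butyldimethylsilyl)oxy]-7-[(3E)-5-hydroxy-3-methylpent-3-en-1-yl]-2,3,6-trimethyltricyclo[5.3.1.0^3,8]undec-9-en-4-ol F5.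
- Sharpless asymmetric epoxidation (Ti(OiPr)4, L-(+)-diethyl tartrate, tBuOOH, CH2Cl2, −20 °C) gives the epoxy alcohol (1R,2R,3S,4R,6R,7S,8S)-10-[(tert-butyldimethylsilyl)oxy]-7-{2-[(2S,3S)-3-(hydroxymethyl)-2-methyloxiran-2-yl]ethyl}-2,3,6-trimethyltricyclo[5.3.1.0^3,8]undec-9-en-4-ol F6.
- PPh3, I2 and imidazole convert the primary alcohol into the epoxy iodide (1R,2R,3S,4R,6R,7S,8S)-10-[(tert-butyldimethylsilyl)oxy]-7-{2-[(2S,3R)-3-(iodomethyl)-2-methyloxiran-2-yl]ethyl}-2,3,6-trimethyltricyclo[5.3.1.0^3,8]undec-9-en-4-ol F7.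
- Zn (EtOH, reflux) opens F7 reductively to the tertiary allylic alcohol 21 with the C–O bond of the carbinol carbon untouched.

Further compounds
F1 | step 4 | (1S)-1-[(2R,5E)-5-methyl-4-oxohept-5-en-2-yl]-4-[(triisopropylsilyl)oxy]cyclohex-3-ene-1-carbaldehyde | O=C[C@]1(CCC(O[Si](C(C)C)(C(C)C)C(C)C)=CC1)[C@H](C)CC(=O)/C(C)=C/C
F2 | step 6 | (6R)-3-[(tert-butyldimethylsilyl)oxy]-6-ethenyl-N,N-dimethyl-6-[(2R,5E)-5-methyl-4-oxohept-5-en-2-yl]cyclohex-2-en-1-amine (C1 epimers converge) | C=C[C@]1(CCC(O[Si](C)(C)C(C)(C)C)=CC1N(C)C)[C@H](C)CC(=O)/C(C)=C/C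
F3 | step 6 | (6R)-3-[(tert-butyldimethylsilyl)oxy]-6-ethenyl-N,N,N-trimethyl-6-[(2R,5E)-5-methyl-4-oxohept-5-en-2-yl]cyclohex-2-en-1-aminium trifluoromethanesulfonate | C=C[C@]1(CCC(O[Si](C)(C)C(C)(C)C)=CC1[N+](C)(C)C)[C@H](C)CC(=O)/C(C)=C/C.[O-]S(=O)(=O)C(F)(F)F
F4 | step 10 | 9-{2-[(1R,2R,3S,4R,6R,7S,8S)-10-[(tert-butyldimethylsilyl)oxy]-4-hydroxy-2,3,6-trimethyltricyclo[5.3.1.0^3,8]undec-9-en-7-yl]ethyl}-9-borabicyclo[3.3.1]nonane | C1CC2CCCC(C1)B2CC[C@@]34C[C@H]5C(O[Si](C)(C)C(C)(C)C)=C[C@@H]3[C@](C)([C@@H]5C)[C@H](O)C[C@H]4C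
F5 | step 10 | (1R,2R,3S,4R,6R,7S,8S)-10-[(tert-butyldimethylsilyl)oxy]-7-[(3E)-5-hydroxy-3-methylpent-3-en-1-yl]-2,3,6-trimethyltricyclo[5.3.1.0^3,8]undec-9-en-4-ol | OC/C=C(\C)CC[C@@]12C[C@H]3C(O[Si](C)(C)C(C)(C)C)=C[C@@H]1[C@](C)([C@@H]3C)[C@H](O)C[C@H]2C
F6 | step 10 | (1R,2R,3S,4R,6R,7S,8S)-10-[(tert-butyldimethylsilyl)oxy]-7-{2-[(2S,3S)-3-(hydroxymethyl)-2-methyloxiran-2-yl]ethyl}-2,3,6-trimethyltricyclo[5.3.1.0^3,8]undec-9-en-4-ol | OC[C@@H]1O[C@@]1(C)CC[C@@]23C[C@H]4C(O[Si](C)(C)C(C)(C)C)=C[C@@H]2[C@](C)([C@@H]4C)[C@H](O)C[C@H]3C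
F7 | step 10 | (1R,2R,3S,4R,6R,7S,8S)-10-[(tert-butyldimethylsilyl)oxy]-7-{2-[(2S,3R)-3-(iodomethyl)-2-methyloxiran-2-yl]ethyl}-2,3,6-trimethyltricyclo[5.3.1.0^3,8]undec-9-en-4-ol | IC[C@@H]1O[C@@]1(C)CC[C@@]23C[C@H]4C(O[Si](C)(C)C(C)(C)C)=C[C@@H]2[C@](C)([C@@H]4C)[C@H](O)C[C@H]3C
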